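## Retrosynthetic overview

1. The C5–O aryl ether is made last but one, by a stereoconvergent SN1 etherification of a tetrahydrochromone C5 carbinol with a 6‑hydroxy‑7‑silyloxychromone; the cis‑fused 6,7‑acetonide directs the attack and sets C5. Global deprotection follows.
2. Both rings of the tetrahydrochromone come from one pot on a sugar‑derived 1,3,5‑triketo lactol: the carbocycle by a C4a–C5 aldol, then the γ‑pyranone by O1–C2 cyclodehydration.
3. C6, C7 and C8 are C2, C3 and C4 of D‑mannose. The triketone comes from a dianion aldol of 6‑phenylhexane‑2,4‑dione with a D‑mannose‑derived aldehyde, then oxidation.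
4. The aromatic half comes from a Claisen/cyclodehydration chromone synthesis, demethylation and 7‑O‑silylation.
5. Ring order: aromatic chromone pyranone (separate branch), then carbocycle, then tetrahydro‑pyranone (same pot). No ring is formed afterwards.

Assumption: diacetone‑D‑mannose is bought as such (otherwise one extra step from D‑mannose).

## Route

Step 1
Reactants: 1 pentane‑2,4‑dione; 2 benzyl bromide
Product: 3 6‑phenylhexane‑2,4‑dione
Conditions: LDA (2.1 equiv), THF, 0 °C; then 2, 0 °C → rt; aq. HCl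
Reagents that add atoms: none
Why: γ‑Alkylation of the acetylacetone dianion (Hauser/Harris dianion alkylation) takes place only at the terminal carbanion; no stereocentre.

Step 2
Reactants: 4 2,3:5,6‑di‑O‑isopropylidene‑α‑D‑mannofuranose; 2 benzyl bromide
Product: 5 benzyl 2,3:5,6‑di‑O‑isopropylidene‑α‑D‑mannofuranoside
Conditions: NaH, DMF, 0 °C → rt
Reagents that add atoms: none
Why: Williamson O‑alkylation of the anomeric alkoxide trans to the 2,3‑acetonide keeps the α‑glycoside and leaves the mannose stereocentres untouched.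

Step 3
Reactants: 5 benzyl 2,3:5,6‑di‑O‑isopropylidene‑α‑D‑mannofuranoside
Product: 6 benzyl 2,3‑O‑isopropylidene‑α‑D‑lyxo‑pentodialdo‑1,4‑furanoside
Conditions: H5IO6 (1.3 equiv), EtOAc, rt
Reagents that add atoms: none
Why: Periodic acid hydrolyses only the terminal 5,6‑acetonide and cleaves the freed glycol in the same flask (one‑pot deprotection/Malaprade cleavage); C2–C4 and the cis‑fused 2,3‑acetonide are untouched.

Step 4
Reactants: 6 benzyl 2,3‑O‑isopropylidene‑α‑D‑lyxo‑pentodialdo‑1,4‑furanoside; 3 6‑phenylhexane‑2,4‑dione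
Product: 7 benzyl (5RS)‑6,8,10,11‑tetradeoxy‑2,3‑O‑isopropylidene‑11‑phenyl‑α‑D‑lyxo‑undecofuranosid‑7,9‑diulose
Conditions: 3 (1.4 equiv), LDA (2.9 equiv), THF, −78 → 0 °C; then 6, −78 °C; AcOH quench
Reagents that add atoms: none
Why: The dilithio dianion of 3, formed at the methyl terminus, adds through its terminal carbanion to the aldehyde at −78 °C faster than it enolises it (Weiler/Harris dianion aldol); the new carbinol is an epimer mixture erased in step 5, and C2–C4 are unchanged.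

Step 5
Reactants: 7 benzyl (5RS)‑6,8,10,11‑tetradeoxy‑2,3‑O‑isopropylidene‑11‑phenyl‑α‑D‑lyxo‑undecofuranosid‑7,9‑diulose
Product: 8 benzyl 6,8,10,11‑tetradeoxy‑2,3‑O‑isopropylidene‑11‑phenyl‑α‑D‑lyxo‑undecofuranosid‑5,7,9‑triulose
Conditions: Dess–Martin periodinane (1.2 equiv), CH2Cl2, 0 °C → rt
Reagents that add atoms: none
Why: Dess–Martin oxidation of the secondary alcohol gives the 1,3,5‑triketone under non‑basic conditions that do not epimerise the α‑alkoxy centre (the future C8).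

Step 6
Reactants: 8 benzyl 6,8,10,11‑tetradeoxy‑2,3‑O‑isopropylidene‑11‑phenyl‑α‑D‑lyxo‑undecofuranosid‑5,7,9‑triulose
Product: 11 (6R,7S,8S)‑5,8‑dihydroxy‑6,7‑(isopropylidenedioxy)‑2‑(2‑phenylethyl)‑5,6,7,8‑tetrahydro‑4H‑chromen‑4‑one as C5 epimers, via triketo lactol 9 (not isolated), via cyclohexanone aldol 10 (not isolated)
Conditions: H2 (1 atm), Pd(OH)2/C, EtOAc, rt; filter; Et3N (0.2 equiv), CH2Cl2, 0 °C → rt; then TFA (10 equiv), 4 Å MS, 0 °C
Reagents that add atoms: none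
Why: Proposed new method: hydrogenolysis of the anomeric benzyl acetal frees lactol 9, whose open hydroxy‑aldehyde form is attacked under mild base by the doubly activated C4a methylene of the triketone (6‑exo intramolecular Knoevenagel‑type aldol, the only feasible ring size; closest precedents are the aldol half of the Ferrier carbocyclisation and Knoevenagel reactions of lactols with 1,3‑diketones) to give carbocycle 10, and acid then cyclodehydrates the triketone to the aromatic 4‑pyranone (Harris‑type γ‑pyrone synthesis), which takes the aldol out of retro‑aldol equilibrium; C6, C7 and C8 are mannose C2, C3 and C4 carried through unchanged, and the new C5 carbinol is a mixture that step 10 corrects.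

Step 7
Reactants: 12 1‑(2‑hydroxy‑4,5‑dimethoxyphenyl)ethan‑1‑one; 13 ethyl 3‑phenylpropanoate
Product: 15 6,7‑dimethoxy‑2‑(2‑phenylethyl)‑4H‑chromen‑4‑one, via aryl diketone 14 (not isolated)
Conditions: NaH (4 equiv), THF, reflux; then conc. HCl, MeOH, 60 °C
Reagents that add atoms: none
Why: Claisen condensation of the ketone enolate with the ester gives the o‑hydroxyaryl 1,3‑diketone, which cyclodehydrates under acid to the 2‑substituted chromone (standard chromone synthesis); no stereocentre.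

Step 8
Reactants: 15 6,7‑dimethoxy‑2‑(2‑phenylethyl)‑4H‑chromen‑4‑one
Product: 16 6,7‑dihydroxy‑2‑(2‑phenylethyl)‑4H‑chromen‑4‑one
Conditions: BBr3 (4 equiv), CH2Cl2, −78 °C → rt; H2O
Reagents that add atoms: none
Why: BBr3 cleaves both aryl methyl ethers (Lewis‑acid ether cleavage) without touching the chromone; no stereocentre.

Step 9
Reactants: 16 6,7‑dihydroxy‑2‑(2‑phenylethyl)‑4H‑chromen‑4‑one
Product: 17 7‑[(tert‑butyldimethylsilyl)oxy]‑6‑hydroxy‑2‑(2‑phenylethyl)‑4H‑chromen‑4‑one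
Conditions: TBSCl (1.05 equiv), imidazole (2.2 equiv), DMF, 0 °C
Reagents that add atoms: tert‑butyldimethylsilyl chloride, CC(C)(C)[Si](C)(C)Cl
Why: The 7‑OH is para‑conjugated to the C4 carbonyl and about two pKa units more acidic than the 6‑OH, so it is ionised by imidazole and silylated first (regioselective silylation), leaving the 6‑OH free.

Step 10
Reactants: 11 (6R,7S,8S)‑5,8‑dihydroxy‑6,7‑(isopropylidenedioxy)‑2‑(2‑phenylethyl)‑5,6,7,8‑tetrahydro‑4H‑chromen‑4‑one; 17 7‑[(tert‑butyldimethylsilyl)oxy]‑6‑hydroxy‑2‑(2‑phenylethyl)‑4H‑chromen‑4‑one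
Product: 18 (5S,6R,7S,8S)‑5‑({7‑[(tert‑butyldimethylsilyl)oxy]‑4‑oxo‑2‑(2‑phenylethyl)‑4H‑chromen‑6‑yl}oxy)‑8‑hydroxy‑6,7‑(isopropylidenedioxy)‑2‑(2‑phenylethyl)‑5,6,7,8‑tetrahydro‑4H‑chromen‑4‑one
Conditions: 17 (1.5 equiv), BF3·OEt2 (0.3 equiv), 4 Å MS, CH2Cl2, −40 → −10 °C
Reagents that add atoms: none
Why: Lewis‑acid dehydrative SN1 etherification in which only the C5 carbinol can ionise (vinylogous oxocarbenium ion through C4a=C8a–O1), both C5 epimers give the same cation, and the 6‑OH of 17 adds to the convex face anti to the cis‑fused 6,7‑acetonide, as nucleophiles do with 2,3‑O‑isopropylidene glycosyl cations, setting C5 as S (5,6‑trans).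

Step 11
Reactants: 18 (5S,6R,7S,8S)‑5‑({7‑[(tert‑butyldimethylsilyl)oxy]‑4‑oxo‑2‑(2‑phenylethyl)‑4H‑chromen‑6‑yl}oxy)‑8‑hydroxy‑6,7‑(isopropylidenedioxy)‑2‑(2‑phenylethyl)‑5,6,7,8‑tetrahydro‑4H‑chromen‑4‑one
Product: 19 (5S,6S,7R,8S)‑6,7,8‑trihydroxy‑5‑{[7‑hydroxy‑4‑oxo‑2‑(2‑phenylethyl)‑4H‑chromen‑6‑yl]oxy}‑2‑(2‑phenylethyl)‑5,6,7,8‑tetrahydro‑4H‑chromen‑4‑one
Conditions: 48% aq. HF, MeCN, 0 °C → rt
Reagents that add atoms: none
Why: Aqueous HF cleaves the aryl silyl ether and hydrolyses the cis‑acetonide in one global deprotection under acidity too mild to ionise the C5 aryl ether, so all four stereocentres are retained.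

## Compound list

1 | pentane‑2,4‑dione (acetylacetone) | CC(=O)CC(C)=O | starting material
2 | benzyl bromide | BrCc1ccccc1 | starting material
3 | 6‑phenylhexane‑2,4‑dione | CC(=O)CC(=O)CCc1ccccc1 | intermediate
4 | 2,3:5,6‑di‑O‑isopropylidene‑α‑D‑mannofuranose (diacetone‑D‑mannose) | O[C@H]1O[C@H]([C@H]2COC(C)(C)O2)[C@@H]2OC(C)(C)O[C@H]12 | starting material
5 | benzyl 2,3:5,6‑di‑O‑isopropylidene‑α‑D‑mannofuranoside | O(Cc1ccccc1)[C@H]1O[C@H]([C@H]2COC(C)(C)O2)[C@@H]2OC(C)(C)O[C@H]12 | intermediate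
6 | benzyl 2,3‑O‑isopropylidene‑α‑D‑lyxo‑pentodialdo‑1,4‑furanoside (C5 aldehyde) | O(Cc1ccccc1)[C@H]1O[C@H](C=O)[C@@H]2OC(C)(C)O[C@H]12 | intermediate
7 | benzyl (5RS)‑6,8,10,11‑tetradeoxy‑2,3‑O‑isopropylidene‑11‑phenyl‑α‑D‑lyxo‑undecofuranosid‑7,9‑diulose (δ‑hydroxy‑β‑diketone, carbinol epimers) | O(Cc1ccccc1)[C@H]1O[C@H](C(O)CC(=O)CC(=O)CCc3ccccc3)[C@@H]2OC(C)(C)O[C@H]12 | intermediate
8 | benzyl 6,8,10,11‑tetradeoxy‑2,3‑O‑isopropylidene‑11‑phenyl‑α‑D‑lyxo‑undecofuranosid‑5,7,9‑triulose (1,3,5‑triketone, enol tautomers) | O(Cc1ccccc1)[C@H]1O[C@H](C(=O)CC(=O)CC(=O)CCc3ccccc3)[C@@H]2OC(C)(C)O[C@H]12 | intermediate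
9 | 6,8,10,11‑tetradeoxy‑2,3‑O‑isopropylidene‑11‑phenyl‑D‑lyxo‑undecofuranos‑5,7,9‑triulose (triketo lactol, anomers; not isolated) | OC1O[C@H](C(=O)CC(=O)CC(=O)CCc3ccccc3)[C@@H]2OC(C)(C)O[C@H]12 | intermediate
10 | (4R,5S,6S)‑3,6‑dihydroxy‑4,5‑(isopropylidenedioxy)‑2‑(3‑oxo‑5‑phenylpentanoyl)cyclohexan‑1‑one (C2/C3 epimers, enol tautomers; not isolated) | O=C1C(C(=O)CC(=O)CCc2ccccc2)C(O)[C@H]2OC(C)(C)O[C@H]2[C@@H]1O | intermediate
11 | (6R,7S,8S)‑5,8‑dihydroxy‑6,7‑(isopropylidenedioxy)‑2‑(2‑phenylethyl)‑5,6,7,8‑tetrahydro‑4H‑chromen‑4‑one (C5 epimers) | O=c1cc(CCc2ccccc2)oc2c1C(O)[C@H]1OC(C)(C)O[C@H]1[C@@H]2O | intermediate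
12 | 1‑(2‑hydroxy‑4,5‑dimethoxyphenyl)ethan‑1‑one | CC(=O)c1cc(OC)c(OC)cc1O | starting material
13 | ethyl 3‑phenylpropanoate | CCOC(=O)CCc1ccccc1 | starting material
14 | 1‑(2‑hydroxy‑4,5‑dimethoxyphenyl)‑5‑phenylpentane‑1,3‑dione (not isolated) | O=C(CC(=O)CCc1ccccc1)c1cc(OC)c(OC)cc1O | intermediate
15 | 6,7‑dimethoxy‑2‑(2‑phenylethyl)‑4H‑chromen‑4‑one | O=c1cc(CCc2ccccc2)oc2cc(OC)c(OC)cc12 | intermediate
16 | 6,7‑dihydroxy‑2‑(2‑phenylethyl)‑4H‑chromen‑4‑one | O=c1cc(CCc2ccccc2)oc2cc(O)c(O)cc12 | intermediate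
17 | 7‑[(tert‑butyldimethylsilyl)oxy]‑6‑hydroxy‑2‑(2‑phenylethyl)‑4H‑chromen‑4‑one | O=c1cc(CCc2ccccc2)oc2cc(O[Si](C)(C)C(C)(C)C)c(O)cc12 | intermediate
18 | (5S,6R,7S,8S)‑5‑({7‑[(tert‑butyldimethylsilyl)oxy]‑4‑oxo‑2‑(2‑phenylethyl)‑4H‑chromen‑6‑yl}oxy)‑8‑hydroxy‑6,7‑(isopropylidenedioxy)‑2‑(2‑phenylethyl)‑5,6,7,8‑tetrahydro‑4H‑chromen‑4‑one | O=c1cc(CCc2ccccc2)oc2c1[C@H](Oc1cc3c(=O)cc(CCc4ccccc4)oc3cc1O[Si](C)(C)C(C)(C)C)[C@H]1OC(C)(C)O[C@H]1[C@@H]2O | intermediate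
19 | (5S,6S,7R,8S)‑6,7,8‑trihydroxy‑5‑{[7‑hydroxy‑4‑oxo‑2‑(2‑phenylethyl)‑4H‑chromen‑6‑yl]oxy}‑2‑(2‑phenylethyl)‑5,6,7,8‑tetrahydro‑4H‑chromen‑4‑one (CNP0248258.1) | O=c1cc(CCc2ccccc2)oc2c1[C@H](Oc1cc3c(=O)cc(CCc4ccccc4)oc3cc1O)[C@@H](O)[C@@H](O)[C@@H]2O | target

## Step count and risks

Total steps: 11. Longest linear sequence: 7 (steps 2, 3, 4, 5, 6, 10, 11 from compound 4).

Most likely to fail:

**Step 6 (one‑pot aldol/cyclodehydration).** The pyranone may close before the aldol, or base may cause β‑elimination and aromatisation. The fallback sets out from 7 and returns at 11, forming the rings one at a time and adjusting the oxidation level last. PPTS in warm benzene cyclodehydrates the δ‑hydroxy‑β‑diketone 7 to the 2,3‑dihydro‑4H‑pyran‑4‑one F1. Hydrogenolysis (H2, Pd(OH)2/C) then frees the lactol F2. LiHMDS (2.2 equiv, THF, −78 °C) closes the carbocycle by an ordinary ketone‑enolate aldol from C4a onto the lactol aldehyde, giving the hexahydrochromenone diol F3. DDQ in hot dioxane dehydrogenates C4a–C8a to give 11.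

**Step 10 (SN1 etherification).** The C5 cation may eliminate towards an aromatic chromone, C‑alkylate the phenol at C8, or show poor facial selectivity. The fallback sets out from 11 and returns at 19, replacing acetonide face control by neighbouring‑group participation and ending under basic instead of acidic conditions. Warm 80% aqueous acetic acid removes the acetonide to give the (6R,7R,8S)‑tetraol F4. Ac2O/pyridine gives the tetraacetate F5. BF3·OEt2 with 17 ionises the C5 acetate with participation of the 6‑acetate (acetoxonium ion), so the phenol enters at C5 trans to O6 and gives the coupled triacetate F6. K2CO3 in methanol removes the three acetates and the aryl silyl ether to give 19.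

**Step 9 (regioselective 7‑O‑silylation).** Silylation may give mixtures, or the silyl group may migrate to O6. The fallback sets out from 16 and returns at 17, fixing the regiochemistry by alkylating the other oxygen first. The dianion of 16 (NaH 2.2 equiv, DMSO) reacts with 4‑methoxybenzyl chloride (1 equiv) at the more nucleophilic 6‑phenoxide to give the 6‑O‑PMB ether F7. TBSCl/imidazole silylates the remaining 7‑OH to give the fully protected chromone F8. DDQ in wet CH2Cl2 removes the PMB group to give 17.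

## Further compounds

F1 | step 6 | benzyl (5RS)‑5,9‑anhydro‑6,8,10,11‑tetradeoxy‑2,3‑O‑isopropylidene‑11‑phenyl‑α‑D‑lyxo‑undec‑8‑enofuranosid‑7‑ulose (2,3‑dihydro‑4H‑pyran‑4‑one) | O(Cc1ccccc1)[C@H]1O[C@H](C3CC(=O)C=C(CCc4ccccc4)O3)[C@@H]2OC(C)(C)O[C@H]12
F2 | step 6 | (5RS)‑5,9‑anhydro‑6,8,10,11‑tetradeoxy‑2,3‑O‑isopropylidene‑11‑phenyl‑D‑lyxo‑undec‑8‑enofuranos‑7‑ulose (lactol) | OC1O[C@H](C3CC(=O)C=C(CCc4ccccc4)O3)[C@@H]2OC(C)(C)O[C@H]12
F3 | step 6 | (6R,7S,8R)‑5,8‑dihydroxy‑6,7‑(isopropylidenedioxy)‑2‑(2‑phenylethyl)‑4a,5,6,7,8,8a‑hexahydro‑4H‑chromen‑4‑one (C4a/C5/C8a epimers) | O=C1C=C(CCc2ccccc2)OC2C1C(O)[C@H]1OC(C)(C)O[C@H]1[C@@H]2O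
F4 | step 10 | (6R,7R,8S)‑5,6,7,8‑tetrahydroxy‑2‑(2‑phenylethyl)‑5,6,7,8‑tetrahydro‑4H‑chromen‑4‑one (C5 epimers) | O=c1cc(CCc2ccccc2)oc2c1C(O)[C@@H](O)[C@@H](O)[C@@H]2O
F5 | step 10 | (6R,7R,8S)‑5,6,7,8‑tetraacetoxy‑2‑(2‑phenylethyl)‑5,6,7,8‑tetrahydro‑4H‑chromen‑4‑one (C5 epimers) | O=c1cc(CCc2ccccc2)oc2c1C(OC(C)=O)[C@@H](OC(C)=O)[C@@H](OC(C)=O)[C@@H]2OC(C)=O
F6 | step 10 | (5S,6R,7R,8S)‑6,7,8‑triacetoxy‑5‑({7‑[(tert‑butyldimethylsilyl)oxy]‑4‑oxo‑2‑(2‑phenylethyl)‑4H‑chromen‑6‑yl}oxy)‑2‑(2‑phenylethyl)‑5,6,7,8‑tetrahydro‑4H‑chromen‑4‑one | O=c1cc(CCc2ccccc2)oc2c1[C@H](Oc1cc3c(=O)cc(CCc4ccccc4)oc3cc1O[Si](C)(C)C(C)(C)C)[C@@H](OC(C)=O)[C@@H](OC(C)=O)[C@@H]2OC(C)=O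
F7 | step 9 | 7‑hydroxy‑6‑[(4‑methoxybenzyl)oxy]‑2‑(2‑phenylethyl)‑4H‑chromen‑4‑one | O=c1cc(CCc2ccccc2)oc2cc(O)c(OCc3ccc(OC)cc3)cc12
F8 | step 9 | 7‑[(tert‑butyldimethylsilyl)oxy]‑6‑[(4‑methoxybenzyl)oxy]‑2‑(2‑phenylethyl)‑4H‑chromen‑4‑one | O=c1cc(CCc2ccccc2)oc2cc(O[Si](C)(C)C(C)(C)C)c(OCc3ccc(OC)cc3)cc12
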